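(The earlier runs and the new flask are calculated from invented constants, noise included.)

The early hours of the two earlier runs were where I began on the quick number you asked for: at 3.00 h Sunday's flask read 15.4 mM of links, more than the 3.36 mM read in Monday's flask, yet by 20.0 h Sunday's links had slid to a reading of 8.80 mM while Monday's had risen to a reading of 4.96 mM.

in all of them: second end groups 20.4 mM (fed, over 1.0 h)

|  | first end groups | remark | time |
|---|---|---|---|
| Monday's | 8 mM | run made earlier |  |
| Sunday's | 110 mM | run made earlier |  |
| south-east | 10 mM |  | 40 h |
| east | 20 mM |  | 40 h |
| south-west | 40 mM |  | 40 h |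
| north | 80 mM |  | 40 h |
| west | 150 mM |  | 40 h |

| run | time / h | links / % | first end groups / % |
|---|---|---|---|
| Monday's | 3.00 | 42 | 50 |
| Monday's | 6.00 | 60 | 28 |
| Monday's | 10.0 | 64 | 19 |
| Monday's | 12.0 | 63 | 16 |
| Monday's | 15.0 | 64 | 15 |
| Monday's | 20.0 | 62 | 11 |
| Sunday's | 3.00 | 14 | 81 |
| Sunday's | 6.00 | 11 | 82 |
| Sunday's | 10.0 | 8 | 83 |
| Sunday's | 12.0 | 12 | 80 |
| Sunday's | 15.0 | 7 | 81 |
| Sunday's | 20.0 | 8 | 81 |

(readings scatter by 1.5 percentage points)

- "hardly changes" means that all values lie within two and a half points (for a concentration: within two and a half percent of the largest)

1. [links] at the end for south-east, east, south-west, north, west, in this order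
2. the shape of the row from first to last (hardly changes / rises all the way / rises, then falls / falls, then rises / falls all the way)

The scale I used was first end groups charged over second end groups charged, with the nearly equal charge of east, 0.980, as its zero; I call it the balance. Each link takes one end group of each kind, so below a balance of one the first end groups are the limiting reagent, and above it the second end groups are. Monday's flask stood at 0.392, and its links read 62% of the limiting charge at 20.0 h. Sunday's flask stood at 5.39, and its links read 8.80 mM, which is 43.1% of the limiting charge. Letting those readings stand for the asked time, I put Monday's share on south-east and east, which gave 6.20 mM and 12.4 mM, and I put Sunday's 8.80 mM on the far side of the balance, so my row rose to about a balance of one and then fell.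

Your forecast differed from mine: it gave 3.8 mM, 4 mM, 4.05 mM, 4.1 mM and 4.15 mM, a row that rises all the way, on the ground that “second-order decay erases most of the memory of the start”.

The flask gave 5.74 mM, 9.68 mM, 9.81 mM, 5.63 mM and 4.88 mM for south-east, east, south-west, north and west, a row that rises, then falls, by these steps:

    first end groups + second end groups ⇌ links (K = 440 M⁻¹, k = 14.9 M⁻¹ h⁻¹)
    first end groups + second end groups → rings, rate k2*[first end groups] as long as [second end groups] is above zero (k = 0.00572 h⁻¹)
    links ⇌ isomer of the product (K = 0.467, k = 0.0505 h⁻¹)
    first end groups → decomposition product (k = 1.30 × 10⁻⁴ h⁻¹)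

With the step to rings switched off, the row rises all the way. The row turned at 29 mM of first end groups, a balance of 1.40, and west, at a balance of 7.35, ended with 0% of its second end groups and 4.88 mM of links after 40.0 h.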